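## Retrosynthetic overview

- **Feature:** ring A (C4a, C5, C6, C7, C8, C8a) is a hexasubstituted benzene. Its adjacent C5-OH and C6-OH can both come from C-Si bonds of a single Si-O-Si bridge. The crowded C8-C3' bond to the pyranone (O1', C2' to C6') can be made earlier, at an unhindered sp carbon.
- **Endgame cuts:** five O-benzyl groups and the C7 acetal; the styryl C=C on C6' (aldol/dehydration with 3,4-bis(benzyloxy)benzaldehyde); C5-O and C6-O (double Tamao oxidation of a benzo-fused oxadisilole).
- **Key cut:** C4a-C8a, C5-C6 and C7-C8 by a fully intramolecular [2+2+2] of a linear triyne. Ring A, ring B and the temporary oxadisilole form together; the pyranone ring is bought in and the styryl catechol ring is attached last.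
- **Triyne:** C(sp)-Si bond from a zinc acetylide and a chlorodisiloxane made from 3,3-diethoxypropyne; C8-C3' by Sonogashira coupling; both alkynes by one-carbon homologation of aldehydes.
- **Stereocentres:** C1, C4 and the C1-C4 chain come from (+)-menthol, by cleaving the C=C of the kinetic silyl enol ether of (+)-menthone.

Key step: step 14

Assumption: the C8-C3' bond carries four ortho substituents and may rotate slowly. The target is drawn without an axial descriptor, so rotamers about this bond are treated as one compound from the key step onwards. The tetralin and pyranone numbering of the overview is used throughout.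

## Route

Step 1
Reactants: 1 (+)-menthol, (1S,2R,5S)
Product: 2 (+)-menthone, (2R,5S)-5-methyl-2-(propan-2-yl)cyclohexanone
Conditions: TEMPO (1 mol %), KBr (10 mol %), aq NaOCl, NaHCO3, CH2Cl2/H2O, 0 °C
Reagents that add atoms: none
Why: TEMPO/hypochlorite oxidation of a secondary alcohol at buffered pH and 0 °C is fast, so the centre alpha to the new ketone should not epimerise to the isomenthone series.

Step 2
Reactants: 2 (+)-menthone
Product: 4 trimethyl{[(3S,6R)-3-methyl-6-(propan-2-yl)cyclohex-1-en-1-yl]oxy}silane, via lithium enolate 3 (not isolated)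
Conditions: LiN(i-Pr)2, THF, −78 °C; Me3SiCl, −78 °C to 0 °C; pentane/aq NaHCO3
Reagents that add atoms: chlorotrimethylsilane, C[Si](C)(C)Cl
Why: kinetic enolate formation and O-silylation; the bulky amide takes a proton from the open ring CH2 and not the tertiary C-H next to isopropyl, so the less substituted enol ether forms and both stereocentres stay untouched.

Step 3
Reactants: 4 kinetic silyl enol ether
Product: 6 (2R,5S)-6-hydroxy-5-methyl-2-(propan-2-yl)hexanoic acid, via oxo acid 5 (not isolated)
Conditions: O3, CH2Cl2/MeOH, −78 °C; NaBH4, −78 °C to rt; aq citric acid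
Reagents that add atoms: ozone, [O-][O+]=O
Why: ozonolysis of a silyl enol ether cleaves the C=C into a silyl ester (acid after work-up) and an aldehyde, and reduction in the same flask converts the epimerisable 2-methyl aldehyde at once into a primary alcohol, leaving the two chain ends differentiated.

Step 4
Reactants: 6 hydroxy acid
Product: 7 methyl (2R,5S)-6-hydroxy-5-methyl-2-(propan-2-yl)hexanoate
Conditions: MeI, K2CO3, DMF, rt
Reagents that add atoms: iodomethane, CI
Why: SN2 alkylation of the carboxylate; K2CO3 ionises only the acid, so the alcohol is not methylated and the alpha centre is not enolised.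

Step 5
Reactants: 7 hydroxy ester
Product: 8 (2R,5S)-6-hydroxy-5-methyl-2-(propan-2-yl)hexanal (in equilibrium with its seven-membered lactol)
Conditions: i-Bu2AlH (2.3 equiv), CH2Cl2, −78 °C; MeOH, then aq potassium sodium tartrate
Reagents that add atoms: none
Why: partial ester reduction; the first equivalent is consumed by the hydroxyl and the second gives an aluminium hemiacetal of the hindered ester that holds at −78 °C and collapses to the aldehyde only on quench.

Step 6
Reactants: 8 hydroxy aldehyde
Product: 9 (2S,5R)-2-methyl-5-(propan-2-yl)hept-6-yn-1-ol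
Conditions: MeC(O)C(N2)P(O)(OMe)2, K2CO3, MeOH, 0 °C to rt
Reagents that add atoms: dimethyl (1-diazo-2-oxopropyl)phosphonate, CC(=O)C(=[N+]=[N-])P(=O)(OC)OC
Why: Ohira-Bestmann homologation (diazoalkene, then 1,2-H shift of the alkylidene carbene) works on hydroxy aldehydes and lactols, and the carbonate base normally leaves alpha-branched aldehydes configurationally intact.

Step 7
Reactants: 10 4-hydroxy-6-methyl-2H-pyran-2-one
Product: 11 4-(benzyloxy)-6-methyl-2H-pyran-2-one
Conditions: BnOH, PPh3, DIAD, THF, 0 °C to rt
Reagents that add atoms: benzyl alcohol, OCc1ccccc1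
Why: Mitsunobu reaction with the acidic 4-OH as pronucleophile gives O4-alkylation without the C3-benzylation that halide/base can cause; benzyl is chosen because a 4-methoxy-2-pyranone is a vinylogous methyl ester that is hard to cleave late, whereas benzyl falls with the other benzyl ethers in step 20.

Step 8
Reactants: 11 benzyloxypyranone
Product: 12 4-(benzyloxy)-3-iodo-6-methyl-2H-pyran-2-one
Conditions: NIS, CF3CO2H (cat.), MeCN, rt, dark
Reagents that add atoms: N-iodosuccinimide, O=C1CCC(=O)N1I
Why: electrophilic iodination; C3 lies between the lactone carbonyl and the 4-alkoxy donor and is the most nucleophilic carbon of a 4-alkoxy-2-pyranone.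

Step 9
Reactants: 9 alkynol; 12 iodopyranone
Product: 13 4-(benzyloxy)-3-[(3R,6S)-7-hydroxy-6-methyl-3-(propan-2-yl)hept-1-ynyl]-6-methyl-2H-pyran-2-one
Conditions: PdCl2(PPh3)2 (5 mol %), CuI (10 mol %), Et3N, THF, rt to 45 °C, Ar
Reagents that add atoms: none
Why: Sonogashira coupling of a 3-iodo-2-pyranone makes the later C8-C3' bond at an unhindered sp carbon, tolerates the free alcohol, and the O-benzyl group blocks cyclisation to a furopyranone.

Step 10
Reactants: 13 alcohol
Product: 14 (2S,5R)-7-[4-(benzyloxy)-6-methyl-2-oxo-2H-pyran-3-yl]-2-methyl-5-(propan-2-yl)hept-6-ynal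
Conditions: Dess-Martin periodinane, CH2Cl2, 0 °C to rt
Reagents that add atoms: none
Why: Dess-Martin oxidation stops at the aldehyde under near-neutral conditions and should neither epimerise the alpha-methyl centre nor touch the alkyne or the pyranone.

Step 11
Reactants: 14 aldehyde
Product: 15 4-(benzyloxy)-6-methyl-3-[(3R,6S)-6-methyl-3-(propan-2-yl)octa-1,7-diynyl]-2H-pyran-2-one
Conditions: MeC(O)C(N2)P(O)(OMe)2, K2CO3, MeOH, 0 °C to rt
Reagents that add atoms: dimethyl (1-diazo-2-oxopropyl)phosphonate, CC(=O)C(=[N+]=[N-])P(=O)(OC)OC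
Why: second Ohira-Bestmann homologation; K2CO3 in MeOH is too weak to condense the C6'-methyl with the aldehyde, and 4-alkoxy-2-pyranones withstand it for the few hours needed.

Step 12
Reactants: 16 3,3-diethoxyprop-1-yne; 17 1,3-dichloro-1,1,3,3-tetramethyldisiloxane
Product: 19 1-chloro-3-(3,3-diethoxyprop-1-ynyl)-1,1,3,3-tetramethyldisiloxane, via lithium acetylide 18 (not isolated)
Conditions: n-BuLi, Et2O, −78 °C; cannulated into 17 (4 equiv), Et2O, −78 °C to rt; filtration under Ar, distillation
Reagents that add atoms: none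
Why: substitution at silicon by a lithium acetylide; inverse addition into excess dichlorodisiloxane favours monosubstitution and the volatile excess is distilled off.

Step 13
Reactants: 15 terminal diyne; 19 chlorodisiloxane
Product: 20 disiloxane-linked triyne, 4-(benzyloxy)-3-[(3R,6S)-8-[3-(3,3-diethoxyprop-1-ynyl)-1,1,3,3-tetramethyldisiloxanyl]-6-methyl-3-(propan-2-yl)octa-1,7-diynyl]-6-methyl-2H-pyran-2-one
Conditions: Zn(OTf)2 (1.2 equiv), Et3N (3 equiv), 19 (1.5 equiv), CH2Cl2, rt; pH 7 buffer, Et3N-washed silica
Reagents that add atoms: none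
Why: electrophilic silylation of a zinc acetylide generated with Zn(OTf)2/Et3N is a known way to silylate terminal alkynes with chlorosilanes, and it is chosen because lithium or magnesium bases would deprotonate the C6'-methyl or attack the lactone, whereas Et3N does neither.

Step 14
Reactants: 20 disiloxane-linked triyne
Product: 21 oxadisilole-fused pyranonyl tetralin: (1R,4S)-tetralin with isopropyl at C1, methyl at C4, a C5-SiMe2-O-SiMe2-C6 bridge, CH(OEt)2 at C7 and 4-(benzyloxy)-6-methyl-2-oxo-2H-pyran-3-yl at C8
Conditions: RhCl(PPh3)3 (10 mol %), degassed toluene (0.01 M), 90 °C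
Reagents that add atoms: none
Why: Proposed new method: monovalent rhodium should bind two neighbouring alkynes of 20 and couple them oxidatively to a rhodacyclopentadiene, the remaining tethered alkyne then inserts and reductive elimination releases the benzene, so that C4a-C8a, C5-C6 and C7-C8 arise in one catalytic cycle. The closest known reaction types are the fully intramolecular Rh- or Co-catalysed [2+2+2] cycloisomerisation of tethered triynes (silyl-ether tethers included) and the cocyclisation of bis(ethynylsilyl) 1,6-diynes to disilaindanes; a Si-O-Si link inside a triyne whose end carries a 2-pyranone has not been shown. Ring B closes as the six-membered ring of the 1,7-diyne unit (C8a to C4a across C1-C4), the oxadisilole as the five-membered ring of the 1,6-diyne unit (C5 to C6 across Si-O-Si, helped by the long C-Si and Si-O bonds), and ring A is the new benzene made of the six sp carbons. No stereocentre is formed: C1 and C4 are propargylic spectators that a neutral, base-free medium should leave untouched, and only the C8-C3' axis is new. The step needs chemoselectivity for the three alkynes over the pyranone diene, the lactone and the acetal, which is secured by the stronger binding of alkynes to soft rhodium, by their enforced proximity and by a temperature below that of pyranone-alkyne Diels-Alder reactions. Regioselectivity is fixed by connectivity, since three alkynes in one chain can give only one hexasubstituted pattern, and high dilution holds back oligomerisation.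

Step 15
Reactants: 21 oxadisilole
Product: 22 catechol: 4-(benzyloxy)-3-[(1R,4S)-7-(diethoxymethyl)-5,6-dihydroxy-4-methyl-1-(propan-2-yl)tetralin-8-yl]-6-methyl-2H-pyran-2-one
Conditions: 30% aq H2O2, KF, KHCO3, THF/MeOH, 0 °C to 40 °C; aq Na2S2O3; used at once
Reagents that add atoms: hydrogen peroxide, OO
Why: Tamao-Fleming oxidation, known for aryl siloxanes and benzo-fused oxasiloles, is run on both C-Si bonds: fluoride or hydroperoxide makes each oxygen-bearing silicon pentacoordinate, the aryl carbon migrates from Si to O at the same ring position, and hydrolysis frees the C5 and C6 hydroxyls while the acetal shields C7 from a Dakin reaction.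

Step 16
Reactants: 22 catechol
Product: 23 dibenzyl ether: 4-(benzyloxy)-3-[(1R,4S)-5,6-bis(benzyloxy)-7-(diethoxymethyl)-4-methyl-1-(propan-2-yl)tetralin-8-yl]-6-methyl-2H-pyran-2-one
Conditions: BnBr, K2CO3, n-Bu4NI (cat.), DMF, 50 °C, Ar
Reagents that add atoms: benzyl bromide, BrCc1ccccc1
Why: Williamson etherification of both phenols protects the air-sensitive catechol in a form that survives LiN(i-Pr)2, and K2CO3 does not deprotonate the pyranone methyl.

Step 17
Reactants: 23 dibenzyl ether; 24 3,4-bis(benzyloxy)benzaldehyde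
Product: 26 aldol adduct 4-(benzyloxy)-3-[(1R,4S)-5,6-bis(benzyloxy)-7-(diethoxymethyl)-4-methyl-1-(propan-2-yl)tetralin-8-yl]-6-{2-[3,4-bis(benzyloxy)phenyl]-2-hydroxyethyl}-2H-pyran-2-one (carbinol epimers), via lithiated pyranone 25 (not isolated)
Conditions: LiN(i-Pr)2 (1.2 equiv), THF, −78 °C; 24; AcOH quench at −78 °C
Reagents that add atoms: none
Why: vinylogous aldol addition; the C6'-methyl is the only acidic site left because C3' is substituted, the dienolate adds through its terminal carbon to the non-enolisable aldehyde, and the new carbinol centre forms without control and is removed in step 18.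

Step 18
Reactants: 26 aldol adduct
Product: 28 (E)-styrylpyranone acetal 4-(benzyloxy)-3-[(1R,4S)-5,6-bis(benzyloxy)-7-(diethoxymethyl)-4-methyl-1-(propan-2-yl)tetralin-8-yl]-6-{(E)-2-[3,4-bis(benzyloxy)phenyl]ethenyl}-2H-pyran-2-one, via mesylate 27 (not isolated)
Conditions: MsCl, Et3N, CH2Cl2, 0 °C; DBU, rt
Reagents that add atoms: none
Why: mesylation and E1cB-type elimination give the fully conjugated styrylpyranone, for which the E alkene is strongly favoured on steric and conjugative grounds.

Step 19
Reactants: 28 styrylpyranone acetal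
Product: 29 penta-O-benzyl heimiomycin B (C7 aldehyde)
Conditions: p-TsOH·H2O (cat.), acetone/H2O, rt
Reagents that add atoms: water, O
Why: acid-catalysed acetal hydrolysis; the electron-rich, crowded benzylic acetal ionises easily, so conditions mild enough for the benzyl ethers, alkene and pyranone suffice, and freeing the aldehyde first keeps an oxocarbenium ion away from the arene scavenger of step 20.

Step 20
Reactants: 29 penta-O-benzyl heimiomycin B
Product: 30 heimiomycin B
Conditions: BCl3 (12 equiv), C6HMe5 (20 equiv), CH2Cl2, −78 °C; MeOH/H2O quench; reversed-phase chromatography under Ar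
Reagents that add atoms: none
Why: Lewis-acid debenzylation with BCl3 and pentamethylbenzene as cation scavenger cleaves aryl and vinylogous-ester benzyl ethers at −78 °C without reducing the alkene, as hydrogenolysis would, and without C-benzylating the catechols.

## Compound list

1 | (+)-menthol, (1S,2R,5S) | C[C@H]1CC[C@@H]([C@H](C1)O)C(C)C | starting material
2 | (+)-menthone, (2R,5S) | C[C@H]1CC[C@@H](C(=O)C1)C(C)C | intermediate
3 | kinetic lithium enolate of 2 | C[C@H]1CC[C@@H](C(O[Li])=C1)C(C)C | intermediate
4 | kinetic trimethylsilyl enol ether, (3S,6R) | C[C@H]1CC[C@@H](C(O[Si](C)(C)C)=C1)C(C)C | intermediate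
5 | (2R,5S)-5-methyl-6-oxo-2-(propan-2-yl)hexanoic acid | C[C@H](C=O)CC[C@@H](C(=O)O)C(C)C | intermediate
6 | (2R,5S)-6-hydroxy-5-methyl-2-(propan-2-yl)hexanoic acid | C[C@H](CO)CC[C@@H](C(=O)O)C(C)C | intermediate
7 | methyl (2R,5S)-6-hydroxy-5-methyl-2-(propan-2-yl)hexanoate | C[C@H](CO)CC[C@@H](C(=O)OC)C(C)C | intermediate
8 | (2R,5S)-6-hydroxy-5-methyl-2-(propan-2-yl)hexanal | C[C@H](CO)CC[C@@H](C=O)C(C)C | intermediate
9 | (2S,5R)-2-methyl-5-(propan-2-yl)hept-6-yn-1-ol | C[C@H](CO)CC[C@@H](C#C)C(C)C | intermediate
10 | 4-hydroxy-6-methyl-2H-pyran-2-one | Cc1cc(O)cc(=O)o1 | starting material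
11 | 4-(benzyloxy)-6-methyl-2H-pyran-2-one | Cc1cc(OCc2ccccc2)cc(=O)o1 | intermediate
12 | 4-(benzyloxy)-3-iodo-6-methyl-2H-pyran-2-one | Cc1cc(OCc2ccccc2)c(I)c(=O)o1 | intermediate
13 | alkynylpyranone alcohol, (3R,6S) side chain | C[C@H](CO)CC[C@@H](C#Cc1c(OCc2ccccc2)cc(C)oc1=O)C(C)C | intermediate
14 | alkynylpyranone aldehyde, (2S,5R) | C[C@H](C=O)CC[C@@H](C#Cc1c(OCc2ccccc2)cc(C)oc1=O)C(C)C | intermediate
15 | pyranonyl 1,7-diyne with free terminal alkyne, (3R,6S) | C[C@H](C#C)CC[C@@H](C#Cc1c(OCc2ccccc2)cc(C)oc1=O)C(C)C | intermediate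
16 | 3,3-diethoxyprop-1-yne | C#CC(OCC)OCC | starting material
17 | 1,3-dichloro-1,1,3,3-tetramethyldisiloxane | C[Si](C)(Cl)O[Si](C)(C)Cl | starting material
18 | lithium 3,3-diethoxyprop-1-ynide | [Li]C#CC(OCC)OCC | intermediate
19 | 1-chloro-3-(3,3-diethoxyprop-1-ynyl)-1,1,3,3-tetramethyldisiloxane | CCOC(OCC)C#C[Si](C)(C)O[Si](C)(C)Cl | intermediate
20 | disiloxane-linked triyne (key-step precursor) | CC(C)[C@@H](CC[C@H](C)C#C[Si](C)(C)O[Si](C)(C)C#CC(OCC)OCC)C#Cc1c(OCc2ccccc2)cc(C)oc1=O | intermediate
21 | oxadisilole-fused pyranonyl tetralin (key-step product), (1R,4S) | CC(C)[C@H]1CC[C@H](C)c2c3c(c(C(OCC)OCC)c(-c4c(OCc5ccccc5)cc(C)oc4=O)c21)[Si](C)(C)O[Si]3(C)C | intermediate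
22 | C5,C6-catechol, (1R,4S) | CC(C)[C@H]1CC[C@H](C)c2c(O)c(O)c(C(OCC)OCC)c(-c3c(OCc4ccccc4)cc(C)oc3=O)c21 | intermediate
23 | C5,C6-dibenzyl ether, (1R,4S) | CC(C)[C@H]1CC[C@H](C)c2c(OCc3ccccc3)c(OCc3ccccc3)c(C(OCC)OCC)c(-c3c(OCc4ccccc4)cc(C)oc3=O)c21 | intermediate
24 | 3,4-bis(benzyloxy)benzaldehyde | O=Cc1ccc(OCc2ccccc2)c(OCc2ccccc2)c1 | starting material
25 | C6'-lithiomethyl derivative (dienolate) of 23 | CC(C)[C@H]1CC[C@H](C)c2c(OCc3ccccc3)c(OCc3ccccc3)c(C(OCC)OCC)c(-c3c(OCc4ccccc4)cc(C[Li])oc3=O)c21 | intermediate
26 | aldol adduct (carbinol epimers) | CC(C)[C@H]1CC[C@H](C)c2c(OCc3ccccc3)c(OCc3ccccc3)c(C(OCC)OCC)c(-c3c(OCc4ccccc4)cc(CC(O)c4ccc(OCc5ccccc5)c(OCc5ccccc5)c4)oc3=O)c21 | intermediate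
27 | mesylate of 26 | CC(C)[C@H]1CC[C@H](C)c2c(OCc3ccccc3)c(OCc3ccccc3)c(C(OCC)OCC)c(-c3c(OCc4ccccc4)cc(CC(OS(C)(=O)=O)c4ccc(OCc5ccccc5)c(OCc5ccccc5)c4)oc3=O)c21 | intermediate
28 | (E)-styrylpyranone acetal | CC(C)[C@H]1CC[C@H](C)c2c(OCc3ccccc3)c(OCc3ccccc3)c(C(OCC)OCC)c(-c3c(OCc4ccccc4)cc(/C=C/c4ccc(OCc5ccccc5)c(OCc5ccccc5)c4)oc3=O)c21 | intermediate
29 | penta-O-benzyl heimiomycin B | CC(C)[C@H]1CC[C@H](C)c2c(OCc3ccccc3)c(OCc3ccccc3)c(C=O)c(-c3c(OCc4ccccc4)cc(/C=C/c4ccc(OCc5ccccc5)c(OCc5ccccc5)c4)oc3=O)c21 | intermediate
30 | heimiomycin B, (1R,4S) | CC(C)[C@H]1CC[C@H](C)c2c(O)c(O)c(C=O)c(-c3c(O)cc(/C=C/c4ccc(O)c(O)c4)oc3=O)c21 | target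

## Counts

- Total step count: 20.
- Longest linear sequence: 17 steps from (+)-menthol (steps 1-6, 9-11, 13-20).

## Steps most likely to fail

**1. Step 14 (key step).**
- **What may go wrong.**
  - The cycle may stall after the first oxidative coupling, because insertion of the third, doubly substituted alkyne has to build a hexasubstituted ring next to the C1 isopropyl group.
  - The pyranone may hold the rhodium.
  - Oligomerisation may compete.
  - Traces of water at 90 °C may open the Si-O-Si link.
- **Fallback (known chemistry).** The disiloxane is replaced by a silyl-ether tether, the class for which fully intramolecular rhodium-catalysed triyne cyclisation and later Tamao oxidation are established. The C6 oxygen is then brought in by a Dakin reaction. The fallback sets out from 16 and 15 and comes back at 22.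
- **Tether.** Compound 16 is hydroxymethylated (n-BuLi, paraformaldehyde) to 4,4-diethoxybut-2-yn-1-ol F1. Excess Me2SiCl2/Et3N gives its chlorodimethylsilyl ether F2.
- **Cyclisation.** Compound 15 is C-silylated with F2 under the conditions of step 13 to the silyl-ether-linked triyne F3. RhCl(PPh3)3 in toluene closes ring A, ring B and a five-membered oxasilole to the benzoxasilole-fused tetralin F4. Its C6 carries a CH2 instead of a second SiMe2 and is less crowded.
- **Oxygenation.** H2O2/KF/KHCO3 gives the C5-phenol C6-benzylic alcohol F5, and MnO2 gives the salicylaldehyde F6. Dakin oxidation (H2O2, aq Na2CO3, THF, 0 °C) of this ortho-hydroxy aldehyde, with C7 still masked as the acetal, gives 22.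

**2. Step 15 (double Tamao oxidation).**
- **What may go wrong.**
  - The second silicon may be lost by protodesilylation once the first phenoxide has formed.
  - Alkaline peroxide may over-oxidise the catechol to a quinone or to ring-cleaved acids.
  - Hydroperoxide may attack the pyranone.
- **Fallback.** Silicon delivers one oxygen only, and the second comes from ortho-oxygenation of the phenol. The fallback sets out from 21 and comes back at 22.
- **Monophenols.** One equivalent of H2O2 with KHCO3, then n-Bu4NF in wet THF, should oxidise one C-Si bond and protodesilylate the other. This gives the C5-phenol F7 and/or the C6-phenol F8.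
- **Convergence.** Each phenol has a single free ortho position, so IBX (DMF, rt) should convert both into the same 5,6-quinone F9. Na2S2O4 in the work-up reduces it to 22, which then never meets alkaline peroxide.

**3. Step 13 (attachment of the tether).**
- **What may go wrong.**
  - Zincation of the alkyl alkyne may be slow.
  - Soft enolisation and O-silylation of the pyranone may consume 19.
  - The Si-Cl or Si-O-Si bonds may hydrolyse during isolation.
- **Fallback.** The order of events is reversed: the C(sp)-Si bond is made from a lithium acetylide before any pyranone is present, and the pyranone enters last. The fallback sets out from 4 and comes back at 20.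
- **Methyl-side alkyne.** Ozonolysis of 4 with Me2S work-up gives 5, now isolated. Ohira-Bestmann homologation (extra K2CO3 for the carboxylate) gives the alkyne acid F10, LiAlH4 gives the alkynol F11, and Et3SiCl/imidazole gives the triethylsilyl ether F12.
- **Tether.** n-BuLi at −78 °C and then 19 give the tethered diyne F13.
- **Isopropyl-side alkyne.** Swern oxidation, which oxidises primary triethylsilyl ethers directly, gives the aldehyde F14. Dimethyl (diazomethyl)phosphonate/KOt-Bu in THF at −78 °C (Seyferth-Gilbert homologation, no methanol) gives the terminal alkyne F15.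
- **Return.** Sonogashira coupling of F15 with 12 under the conditions of step 9 gives 20.

## Further compounds

F1 | step 14 | 4,4-diethoxybut-2-yn-1-ol | OCC#CC(OCC)OCC
F2 | step 14 | chloro[(4,4-diethoxybut-2-yn-1-yl)oxy]dimethylsilane | C[Si](C)(Cl)OCC#CC(OCC)OCC
F3 | step 14 | silyl-ether-linked triyne | CC(C)[C@@H](CC[C@H](C)C#C[Si](C)(C)OCC#CC(OCC)OCC)C#Cc1c(OCc2ccccc2)cc(C)oc1=O
F4 | step 14 | benzoxasilole-fused tetralin (C5-SiMe2-O-CH2-C6), (1R,4S) | CC(C)[C@H]1CC[C@H](C)c2c3c(c(C(OCC)OCC)c(-c4c(OCc5ccccc5)cc(C)oc4=O)c21)CO[Si]3(C)C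
F5 | step 14 | C5-phenol C6-benzylic alcohol | CC(C)[C@H]1CC[C@H](C)c2c(O)c(CO)c(C(OCC)OCC)c(-c3c(OCc4ccccc4)cc(C)oc3=O)c21
F6 | step 14 | C5-hydroxy C6-carbaldehyde (salicylaldehyde) | CC(C)[C@H]1CC[C@H](C)c2c(O)c(C=O)c(C(OCC)OCC)c(-c3c(OCc4ccccc4)cc(C)oc3=O)c21
F7 | step 15 | C5-phenol (C6-H) | CC(C)[C@H]1CC[C@H](C)c2c(O)cc(C(OCC)OCC)c(-c3c(OCc4ccccc4)cc(C)oc3=O)c21
F8 | step 15 | C6-phenol (C5-H) | CC(C)[C@H]1CC[C@H](C)c2cc(O)c(C(OCC)OCC)c(-c3c(OCc4ccccc4)cc(C)oc3=O)c21
F9 | step 15 | 5,6-quinone | CC(C)[C@H]1CC[C@H](C)C2=C1C(-c1c(OCc3ccccc3)cc(C)oc1=O)=C(C(OCC)OCC)C(=O)C2=O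
F10 | step 13 | (2R,5S)-5-methyl-2-(propan-2-yl)hept-6-ynoic acid | C[C@H](C#C)CC[C@@H](C(=O)O)C(C)C
F11 | step 13 | (2R,5S)-5-methyl-2-(propan-2-yl)hept-6-yn-1-ol | C[C@H](C#C)CC[C@@H](CO)C(C)C
F12 | step 13 | triethylsilyl ether of F11 | C[C@H](C#C)CC[C@@H](CO[Si](CC)(CC)CC)C(C)C
F13 | step 13 | tethered diyne triethylsilyl ether | C[C@H](C#C[Si](C)(C)O[Si](C)(C)C#CC(OCC)OCC)CC[C@@H](CO[Si](CC)(CC)CC)C(C)C
F14 | step 13 | tethered diyne aldehyde, (2R,5S) | C[C@H](C#C[Si](C)(C)O[Si](C)(C)C#CC(OCC)OCC)CC[C@@H](C=O)C(C)C
F15 | step 13 | tethered triyne with free terminal alkyne, (3S,6R) | C[C@H](C#C[Si](C)(C)O[Si](C)(C)C#CC(OCC)OCC)CC[C@@H](C#C)C(C)C
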